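## Structural features

Agastinol is a 2,3,4-trisubstituted tetrahydrofuran (ring atoms O1, C2, C3, C4, C5). C2 carries a 4-hydroxy-3-methoxyphenyl ring, C3 a CH2O group acylated by 4-hydroxybenzoic acid, C4 a 4-hydroxy-3-methoxybenzyl group, and C5 is an unsubstituted OCH2. The three stereocentres are contiguous, C2 (R), C3 (S) and C4 (S): the aryl group on C2 is trans to the C3 side chain, and the C3 and C4 side chains are cis. Fragile elements are the three free phenols, the aryl ester on a primary carbinol (cleaved by hydroxide, alkoxide or unbuffered fluoride) and the C2–O1 bond, which is benzylic and para to oxygen and so open to acid ionisation and to hydrogenolysis. The real difficulty is stereochemical: the less stable 3,4-cis relation has to be installed kinetically next to a 2,3-trans pair, while three oxygen functions are kept apart. C5 is the only ring carbon without a substituent and lies between O1 and C4, so a ring closed by joining O1 to C5 creates no stereocentre. With C4 as a carbonyl carbon and C5 as a diazo carbon, the C2 hydroxyl of an anti-aldol fragment closes the ring by O–H insertion after the aldol has fixed C2 and C3. The ketone left at C4 is the anchor for the benzyl group, and C3, the only enolisable stereocentre, has one stereogenic neighbour and prefers the required trans arrangement.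

## Logic of the disconnections

**26 from 24.** Cut: the three O–CH2Ph bonds of the phenols and the two C–H bonds at C4 and at the benzylic carbon, which become an exocyclic C4=C bond. Reason: one hydrogenation sets C4 and frees all phenols, so the polar, oxidisable groups and the 3,4-cis relation appear only at the end. Gain: no stereocentre at C4 and no free phenol in any intermediate. Demand: hydrogen must reach C4 on the face away from the C3 acyloxymethyl group, and the benzylic C2–O1 bond must outlast the catalyst.

**24 from 22 and 23; 22 from 21.** Cut: the ester C(=O)–O bond, then the Si–O bond on the primary oxygen. Reason: the base-labile aryl ester enters only after all ylide and fluoride chemistry. Gain: a commercial protected acid (23) and a molecule with a single hydroxyl. Demand: the silyl group must survive everything up to 21 and come off beside benzyl ethers.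

**21 from 17 and 19; 19 from 18.** Cut: the exocyclic C4=C double bond, then the benzylic C–P bond. Reason: the carbonyl at C4 is what the ring closure leaves behind, and an sp2 carbon at C4 postpones the cis problem to a face-selective reduction. Gain: the second aryl unit comes from a one-step phosphonium salt. Demand: carbonyl addition must outrun enolisation toward C3 or C5 and loss of silanolate from the β-position.

**17 from 16.** Cut: O1–C5, the bond of the key step. Reason: C5 is unsubstituted and flanked by O1 and the C4 carbonyl, so a diazo carbon at C5 and the C2 hydroxyl close the ring without a new stereocentre. Gain: the ring is removed and an acyclic chain with two adjacent stereocentres remains. Demand: O–H insertion must beat attack on the C2 aryl ring and on the other ether oxygens. For this reason 16 carries the phenol as a benzyl ether (inert to the hydroperoxide, acid and fluoride steps, where an aryl silyl ether would be lost). Its primary oxygen is a TBDPS ether: the bulky, weakly basic oxygen is a poor carbenoid ligand and survives the acidic unmasking of the C2 hydroxyl.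

**16 from 15; 15 from 13.** Cut: the Si–O bond on the C2 oxygen, then the bond between the acyl carbon C4 and the diazomethyl carbon C5. Reason: acylation of CH2N2 by an activated acid is the standard entry to a terminal diazoketone. Gain: a carboxylic acid. Demand: the C2 hydroxyl must be masked during activation by a group (TES) that is removed without harming the diazoketone or the primary silyl ether.

**13 from 11; 11 from 9; 9 from 6 and 7.** Cut: the temporary Si–O bond, the acyl–N bond to the auxiliary, then the C2–C3 bond. Reason: C2–C3 joins a benzaldehyde carbon to the α-carbon of a 3-oxygenated propanoyl unit, and an auxiliary-controlled anti-aldol sets both stereocentres in one step. Gain: an achiral aldehyde and an imide. Demand: anti selectivity in the (2S,3R) sense, and no β-elimination of silanolate from the enolate.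

**6 from 3 and 4; 3 from 2; 2 from 1.** Cut: the imide N–C(=O) bond, the methyl ester, the O–Si bond. Reason: routine functional-group steps to a commercial hydroxy ester and a commercial auxiliary. Gain: only commercial materials remain. Demand: N-acylation without a strong base, so that the β-silyloxy acid does not eliminate.

## Other disconnections considered

**Alternative 1:** The cut removes the C3–C(exocyclic) and C4–C(benzylic) bonds together. In the forward direction the arylketene A2 and the (R)-2-aryl-2,5-dihydrofuran A1 would combine in an EtAlCl2-promoted [2+2] cycloaddition to the cis-fused cyclobutanone A3. Baeyer–Villiger insertion of oxygen between the carbonyl and benzylic carbons, hydrogenolysis of the benzylic C–O bond so created and reduction of the carboxyl group would then reveal the C4 benzyl and C3 CH2OH groups.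

- In its favour: the cis ring fusion enforces the 3,4-cis relation, and on this point the alternative is better than the chosen plan, which relies on the facial selectivity of a hydrogenation. Two C–C bonds form at once. A1 could in principle come from one catalytic enantioselective Heck-type arylation, which is better than an auxiliary sequence for the first stereocentre.
- Against it here: the two alkene carbons of A1 are electronically alike, so the regiochemistry (carbonyl carbon to C3) rests only on the steric bias of the C2 aryl group. The monosubstituted ketene A2 tends to dimerise. The C2–O1 bond of A1 is both allylic and benzylic and para to oxygen, so a strong Lewis acid can ionise it (ring opening, racemisation, aromatisation) and attack the aryl silyl ethers. The later peracid step meets two electron-rich arenes.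
- Comparison: on structure both plans fix C2 first and relay it; the alternative is better at C4 and equal at C3. On mechanism the chosen carbenoid closure is neutral and milder than a cationic cycloaddition. On step economy the alternative is shorter up to A3 but needs oxidation, hydrogenolysis, reduction, esterification and deprotection afterwards, so the two are about equal in length.
- Nomenclature correction: A3 is a 4,7-diaryl-3-oxabicyclo[3.2.0]heptan-6-one. A 2,7-diaryl locant set would belong to the regioisomer with the carbonyl on the other bridgehead.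

**Alternative 2:** The cut is the C3–C4 bond, remade by a 1,2-shift. Photolysis of the 3-diazotetrahydropyran-4-one A4 in methanol would expel N2, the benzyl-bearing ring carbon would migrate with retention to the carbene carbon (Wolff rearrangement), and the ketene would be trapped as the methyl ester A5 on the contracted ring.

- In its favour: the two stereocentres of A4 are 1,4-related and trans-diequatorial, so they are under thermodynamic control. The six-membered ring could be made by a catalytic enantioselective hetero-Diels–Alder reaction, which is better than an auxiliary. The benzyl group is carried through and C4 is transferred with retention, so on C4 the alternative is equal or better.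
- Against it here: C3 becomes a stereocentre only when the ketene is trapped, and nothing controls it. The needed epimer has the ester cis to the benzyl group and trans to the aryl group, the other epimer the reverse; the two should be close in energy, so equilibration at the enolisable C3 would not help either. The diazo group must be placed next to the benzylic C2 by a deformylative transfer, and the ester needs a later reduction.
- Comparison: on structure the chosen plan is better at C3 (set by the aldol and kept) and the alternative better at C4. On mechanism both use a diazoketone, but the chosen step creates no stereocentre while the alternative creates the hardest one in its least controlled event. Step economy is equal within a step or two.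
- Nomenclature correction: by the sequence rules A5 is (2R,3R,4S), because the ester carbon outranks C2 at C3. A (3S) label would describe the C3 epimer.

**Alternative 3:** The cut is the C4–C5 bond. Bu3SnH would generate the O1–CH2 radical from the phenylselanylmethyl ether A6; 5-exo-dig addition to the aryl alkyne and hydrogen transfer to the vinyl radical would give the 4-benzylidene tetrahydrofuran A7.

- In its favour: ring and benzylidene arise in one neutral step, so no olefination of an enolisable ketone is needed; on this point the alternative is better than step 11 of the chosen plan. C3 is never α to a carbonyl once the ring exists, so it is equal or better on the integrity of C3. A7 is the silyl-protected counterpart of 21, so the end game would be equal.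
- Against it here: A6 lies farther from the aldol stage than 16 does. The carboxyl carbon must become an aryl alkyne next to an epimerisable α-stereocentre (reduction, oxidation, alkynylation, arylation), and a hindered benzylic hydroxyl must be alkylated with a chloromethyl selenide. Tin and selenium are used stoichiometrically. The radical may be reduced before it cyclises or may abstract hydrogen 1,5 from the CH2OSi group.
- Comparison: on structure the stereochemical logic is the same (C2 and C3 from an anti aldol, C4 by hydrogenation), so the plans are equal. On mechanism the radical closure is as chemoselective as the carbenoid closure and avoids diazomethane, at the price of tin. On step economy it is about three steps longer before the ring closure and one shorter after it, so longer overall.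

Key step: step 9

Assumption: 4, 7, 18 and 23 are taken as commercial, and the aldol of step 4 is taken to follow the chelated Z-enolate model (aldehyde on the enolate face away from the auxiliary benzyl group), so that the (R)-auxiliary gives the (2S,3R) anti adduct.

## Route

Step 1
Reactants: 1 methyl 3-hydroxypropanoate
Product: 2 methyl 3-[(tert-butyldiphenylsilyl)oxy]propanoate
Conditions: TBDPSCl, imidazole, CH2Cl2, 0 °C to rt
Reagents that add atoms: tert-butyl(chloro)diphenylsilane (TBDPSCl), CC(C)(C)[Si](Cl)(c1ccccc1)c1ccccc1
Why: Imidazole-promoted silylation of a primary alcohol; TBDPS is chosen because it withstands hydroxide, mild acid and ylide later and leaves the ether oxygen a poor donor toward the carbenoid of step 9.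

Step 2
Reactants: 2 methyl 3-[(tert-butyldiphenylsilyl)oxy]propanoate
Product: 3 3-[(tert-butyldiphenylsilyl)oxy]propanoic acid
Conditions: LiOH·H2O, THF–H2O (3:1), 0 °C to rt; then 1 M HCl to pH 3
Reagents that add atoms: lithium hydroxide (supplies the carboxyl OH oxygen), [Li+].[OH-]
Why: Ester saponification; hydroxide adds to the ester carbonyl much faster than it can trigger β-elimination, and a primary TBDPS ether is stable to aqueous LiOH.

Step 3
Reactants: 3 3-[(tert-butyldiphenylsilyl)oxy]propanoic acid; 4 (R)-4-benzyloxazolidin-2-one
Product: 6 (R)-4-benzyl-3-{3-[(tert-butyldiphenylsilyl)oxy]propanoyl}oxazolidin-2-one, via mixed pivalic anhydride 5 (not isolated)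
Conditions: PivCl, Et3N, THF, −20 °C; then 4, LiCl, −20 °C to rt
Reagents that add atoms: none
Why: N-acylation of an oxazolidinone through a mixed pivalic anhydride; the hindered pivaloyl carbonyl steers attack to the wanted acyl group, and the LiCl/amine protocol avoids a strong base that could eliminate the β-silyloxy group.

Step 4
Reactants: 6 (R)-4-benzyl-3-{3-[(tert-butyldiphenylsilyl)oxy]propanoyl}oxazolidin-2-one; 7 4-(benzyloxy)-3-methoxybenzaldehyde
Product: 9 (R)-4-benzyl-3-[(2S,3R)-3-[4-(benzyloxy)-3-methoxyphenyl]-2-{[(tert-butyldiphenylsilyl)oxy]methyl}-3-hydroxypropanoyl]oxazolidin-2-one, via O-trimethylsilyl aldol adduct 8 (not isolated)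
Conditions: MgCl2 (20 mol%), Et3N, TMSCl, EtOAc, 23 °C; then citric acid (cat.), MeOH, 0 °C
Reagents that add atoms: none
Why: Magnesium halide-catalysed anti-aldol reaction of an N-acyloxazolidinone with silyl turnover; the chelated Z-magnesium enolate should be attacked by the aromatic aldehyde on the face away from the auxiliary benzyl group through a boat-like transition state, setting C2 (R) and C3 (S) as the anti pair. Mild acidic methanolysis then removes only the TMS ether.

Step 5
Reactants: 9 (R)-4-benzyl-3-[(2S,3R)-3-[4-(benzyloxy)-3-methoxyphenyl]-2-{[(tert-butyldiphenylsilyl)oxy]methyl}-3-hydroxypropanoyl]oxazolidin-2-one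
Product: 11 (2S,3R)-3-[4-(benzyloxy)-3-methoxyphenyl]-2-{[(tert-butyldiphenylsilyl)oxy]methyl}-3-hydroxypropanoic acid, via peroxy acid 10 (not isolated)
Conditions: LiOH·H2O, 30% H2O2, THF–H2O (4:1), 0 °C; then aq. Na2SO3; then 1 M HCl to pH 3
Reagents that add atoms: hydrogen peroxide, OO
Why: Hydroperoxide cleavage of the imide at the exocyclic carbonyl followed by sulfite reduction of the peracid; the weakly basic α-nucleophile should avoid retro-aldol and epimerisation, the free hydroxyl keeps the imide unhindered, and benzyl and TBDPS ethers are inert. The auxiliary 4 is recovered.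

Step 6
Reactants: 11 (2S,3R)-3-[4-(benzyloxy)-3-methoxyphenyl]-2-{[(tert-butyldiphenylsilyl)oxy]methyl}-3-hydroxypropanoic acid
Product: 13 (2S,3R)-3-[4-(benzyloxy)-3-methoxyphenyl]-2-{[(tert-butyldiphenylsilyl)oxy]methyl}-3-[(triethylsilyl)oxy]propanoic acid, via bis(triethylsilyl) derivative 12 (not isolated)
Conditions: TESCl, imidazole, DMF, 0 °C to rt; then MeOH–H2O, K2CO3 (cat.), 0 °C; citrate buffer pH 5
Reagents that add atoms: chlorotriethylsilane (TESCl), CC[Si](Cl)(CC)CC
Why: Exhaustive silylation followed by selective solvolysis of the far more labile silyl ester; the temporary TES ether keeps the benzylic hydroxyl from forming a carbonate or a β-lactone when the carboxyl group is activated.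

Step 7
Reactants: 13 (2S,3R)-3-[4-(benzyloxy)-3-methoxyphenyl]-2-{[(tert-butyldiphenylsilyl)oxy]methyl}-3-[(triethylsilyl)oxy]propanoic acid
Product: 15 (3S,4R)-4-[4-(benzyloxy)-3-methoxyphenyl]-3-{[(tert-butyldiphenylsilyl)oxy]methyl}-1-diazo-4-[(triethylsilyl)oxy]butan-2-one, via mixed isobutyl carbonic anhydride 14 (not isolated)
Conditions: i-BuOCOCl, N-methylmorpholine, THF, −20 °C; then CH2N2, Et2O, −20 to 0 °C
Reagents that add atoms: diazomethane, C=[N+]=[N-]
Why: Acylation of diazomethane by a mixed carbonic anhydride (first stage of the Arndt–Eistert sequence); activation at low temperature without an acid chloride should leave the α-stereocentre and both silyl ethers untouched.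

Step 8
Reactants: 15 (3S,4R)-4-[4-(benzyloxy)-3-methoxyphenyl]-3-{[(tert-butyldiphenylsilyl)oxy]methyl}-1-diazo-4-[(triethylsilyl)oxy]butan-2-one
Product: 16 (3S,4R)-4-[4-(benzyloxy)-3-methoxyphenyl]-3-{[(tert-butyldiphenylsilyl)oxy]methyl}-1-diazo-4-hydroxybutan-2-one
Conditions: PPTS (0.2 equiv), MeOH–CH2Cl2 (1:1), 0 °C
Reagents that add atoms: none
Why: Acid-catalysed methanolysis of a triethylsilyl ether; TES is orders of magnitude more acid-labile than TBDPS, and a pyridinium acid is too weak to protonate the diazoketone. Fluoride sources are avoided because HF adds to diazoketones.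

Step 9
Reactants: 16 (3S,4R)-4-[4-(benzyloxy)-3-methoxyphenyl]-3-{[(tert-butyldiphenylsilyl)oxy]methyl}-1-diazo-4-hydroxybutan-2-one
Product: 17 (4S,5R)-5-[4-(benzyloxy)-3-methoxyphenyl]-4-{[(tert-butyldiphenylsilyl)oxy]methyl}dihydrofuran-3(2H)-one
Conditions: Rh2(OAc)4 (1 mol%), CH2Cl2, rt, slow addition of 16 at high dilution
Reagents that add atoms: none
Why: Rh2(OAc)4 decomposes the diazoketone with loss of N2 to an electrophilic rhodium carbenoid at C5; the C2 hydroxyl oxygen adds to it to give an oxonium ylide, and a proton shift releases the catalyst and the cyclic ether. The closest known reaction type is the dirhodium-catalysed intramolecular O–H insertion of hydroxy diazoketones to 3-oxotetrahydrofurans. The one ring formed, the tetrahydrofuran O1–C2–C3–C4–C5, closes by five-membered attack of oxygen on the carbenoid carbon with the C=Rh bond exocyclic (formally 5-exo), making only the O1–C5 bond. No stereocentre is created: C5 becomes a CH2 group, C2 is not touched, and C3, now α to the C4 ketone, keeps the configuration set by the anti-aldol reaction, which is also the thermodynamically preferred 2,3-trans arrangement should any enolisation occur. The step needs chemoselectivity for O–H insertion over attack of the carbenoid on the electron-rich C2 aryl ring (a six-membered approach to the ortho carbon), over ylide formation at the silyl ether oxygen and over carbene dimerisation. The substrate secures this through an unhindered secondary hydroxyl placed for five-membered closure and a bulky, weakly basic TBDPS ether oxygen; slow addition at high dilution to a carboxylate catalyst of moderate electrophilicity does the rest.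

Step 10
Reactants: 18 [4-(benzyloxy)-3-methoxyphenyl]methanol
Product: 19 {[4-(benzyloxy)-3-methoxyphenyl]methyl}triphenylphosphonium bromide
Conditions: PPh3·HBr, MeCN, reflux
Reagents that add atoms: triphenylphosphine hydrobromide, [Br-].[PH+](c1ccccc1)(c1ccccc1)c1ccccc1
Why: Direct conversion of an electron-rich benzylic alcohol into its phosphonium salt (protonation, ionisation assisted by the para oxygen, capture by PPh3); the aryl benzyl ether is stable to this mild acid.

Step 11
Reactants: 19 {[4-(benzyloxy)-3-methoxyphenyl]methyl}triphenylphosphonium bromide; 17 (4S,5R)-5-[4-(benzyloxy)-3-methoxyphenyl]-4-{[(tert-butyldiphenylsilyl)oxy]methyl}dihydrofuran-3(2H)-one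
Product: 21 tert-butyl{[(2R,3S,4Z)-2-[4-(benzyloxy)-3-methoxyphenyl]-4-{[4-(benzyloxy)-3-methoxyphenyl]methylidene}tetrahydrofuran-3-yl]methoxy}diphenylsilane (Z isomer drawn; the E isomer may accompany it), via benzylidenephosphorane 20 (not isolated)
Conditions: 19, KN(SiMe3)2, THF, 0 °C; then 17, 0 °C to rt
Reagents that add atoms: none
Why: Wittig olefination of a ketone with a semi-stabilised ylide; the α-alkoxy ketone is an electrophilic carbonyl, so addition should outrun enolisation under salt-free conditions. Either alkene geometry is acceptable because it is erased in step 14, and C3 can only equilibrate toward the trans arrangement it already has.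

Step 12
Reactants: 21 tert-butyl{[(2R,3S,4Z)-2-[4-(benzyloxy)-3-methoxyphenyl]-4-{[4-(benzyloxy)-3-methoxyphenyl]methylidene}tetrahydrofuran-3-yl]methoxy}diphenylsilane
Product: 22 [(2R,3S,4Z)-2-[4-(benzyloxy)-3-methoxyphenyl]-4-{[4-(benzyloxy)-3-methoxyphenyl]methylidene}tetrahydrofuran-3-yl]methanol
Conditions: Bu4NF, THF, 0 °C to rt
Reagents that add atoms: none
Why: Fluoride-induced desilylation driven by the Si–F bond; benzyl ethers, the styrene and the benzylic ring ether are inert, and no ester is present yet.

Step 13
Reactants: 22 [(2R,3S,4Z)-2-[4-(benzyloxy)-3-methoxyphenyl]-4-{[4-(benzyloxy)-3-methoxyphenyl]methylidene}tetrahydrofuran-3-yl]methanol; 23 4-(benzyloxy)benzoic acid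
Product: 24 [(2R,3S,4Z)-2-[4-(benzyloxy)-3-methoxyphenyl]-4-{[4-(benzyloxy)-3-methoxyphenyl]methylidene}tetrahydrofuran-3-yl]methyl 4-(benzyloxy)benzoate
Conditions: DIC, DMAP (cat.), CH2Cl2, 0 °C to rt
Reagents that add atoms: none
Why: Steglich esterification (carbodiimide activation with DMAP acyl transfer) of the only free hydroxyl, a primary alcohol, under neutral conditions.

Step 14
Reactants: 24 [(2R,3S,4Z)-2-[4-(benzyloxy)-3-methoxyphenyl]-4-{[4-(benzyloxy)-3-methoxyphenyl]methylidene}tetrahydrofuran-3-yl]methyl 4-(benzyloxy)benzoate
Product: 26 agastinol, via tris(O-benzyl)agastinol 25 (not isolated)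
Conditions: H2 (1 atm), 10% Pd/C, EtOAc, rt, stopped after uptake
Reagents that add atoms: none
Why: Heterogeneous hydrogenation and hydrogenolysis over Pd/C; the exocyclic alkene should bind the metal on the face anti to the C3 acyloxymethyl group, so hydrogen arrives at C4 from that side and the benzyl group ends cis to the C3 substituent (C4 = S). The three aryl benzyl ethers are cleaved in the same flask, and a neutral aprotic solvent with a short contact time protects the benzylic C2–O1 bond.

## Compound list

1 | methyl 3-hydroxypropanoate | COC(=O)CCO | starting material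
2 | methyl 3-[(tert-butyldiphenylsilyl)oxy]propanoate | COC(=O)CCO[Si](c1ccccc1)(c1ccccc1)C(C)(C)C | intermediate
3 | 3-[(tert-butyldiphenylsilyl)oxy]propanoic acid | OC(=O)CCO[Si](c1ccccc1)(c1ccccc1)C(C)(C)C | intermediate
4 | (R)-4-benzyloxazolidin-2-one | O=C1N[C@H](Cc2ccccc2)CO1 | starting material
5 | 3-[(tert-butyldiphenylsilyl)oxy]propanoic pivalic anhydride | CC(C)(C)C(=O)OC(=O)CCO[Si](c1ccccc1)(c1ccccc1)C(C)(C)C | intermediate
6 | (R)-4-benzyl-3-{3-[(tert-butyldiphenylsilyl)oxy]propanoyl}oxazolidin-2-one | O=C(CCO[Si](c1ccccc1)(c1ccccc1)C(C)(C)C)N1[C@H](Cc2ccccc2)COC1=O | intermediate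
7 | 4-(benzyloxy)-3-methoxybenzaldehyde | COc1cc(C=O)ccc1OCc1ccccc1 | starting material
8 | (R)-4-benzyl-3-[(2S,3R)-3-[4-(benzyloxy)-3-methoxyphenyl]-2-{[(tert-butyldiphenylsilyl)oxy]methyl}-3-[(trimethylsilyl)oxy]propanoyl]oxazolidin-2-one | C[Si](C)(C)O[C@@H](c1ccc(OCc2ccccc2)c(OC)c1)[C@@H](C(=O)N1[C@H](Cc2ccccc2)COC1=O)CO[Si](c1ccccc1)(c1ccccc1)C(C)(C)C | intermediate
9 | (R)-4-benzyl-3-[(2S,3R)-3-[4-(benzyloxy)-3-methoxyphenyl]-2-{[(tert-butyldiphenylsilyl)oxy]methyl}-3-hydroxypropanoyl]oxazolidin-2-one | O[C@@H](c1ccc(OCc2ccccc2)c(OC)c1)[C@@H](C(=O)N1[C@H](Cc2ccccc2)COC1=O)CO[Si](c1ccccc1)(c1ccccc1)C(C)(C)C | intermediate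
10 | (2S,3R)-3-[4-(benzyloxy)-3-methoxyphenyl]-2-{[(tert-butyldiphenylsilyl)oxy]methyl}-3-hydroxypropaneperoxoic acid (formed as its lithium salt) | O[C@@H](c1ccc(OCc2ccccc2)c(OC)c1)[C@@H](C(=O)OO)CO[Si](c1ccccc1)(c1ccccc1)C(C)(C)C | intermediate
11 | (2S,3R)-3-[4-(benzyloxy)-3-methoxyphenyl]-2-{[(tert-butyldiphenylsilyl)oxy]methyl}-3-hydroxypropanoic acid | O[C@@H](c1ccc(OCc2ccccc2)c(OC)c1)[C@@H](C(=O)O)CO[Si](c1ccccc1)(c1ccccc1)C(C)(C)C | intermediate
12 | triethylsilyl (2S,3R)-3-[4-(benzyloxy)-3-methoxyphenyl]-2-{[(tert-butyldiphenylsilyl)oxy]methyl}-3-[(triethylsilyl)oxy]propanoate | CC[Si](CC)(CC)O[C@@H](c1ccc(OCc2ccccc2)c(OC)c1)[C@@H](C(=O)O[Si](CC)(CC)CC)CO[Si](c1ccccc1)(c1ccccc1)C(C)(C)C | intermediate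
13 | (2S,3R)-3-[4-(benzyloxy)-3-methoxyphenyl]-2-{[(tert-butyldiphenylsilyl)oxy]methyl}-3-[(triethylsilyl)oxy]propanoic acid | CC[Si](CC)(CC)O[C@@H](c1ccc(OCc2ccccc2)c(OC)c1)[C@@H](C(=O)O)CO[Si](c1ccccc1)(c1ccccc1)C(C)(C)C | intermediate
14 | mixed anhydride of 13 with isobutyl hydrogen carbonate | CC[Si](CC)(CC)O[C@@H](c1ccc(OCc2ccccc2)c(OC)c1)[C@@H](C(=O)OC(=O)OCC(C)C)CO[Si](c1ccccc1)(c1ccccc1)C(C)(C)C | intermediate
15 | (3S,4R)-4-[4-(benzyloxy)-3-methoxyphenyl]-3-{[(tert-butyldiphenylsilyl)oxy]methyl}-1-diazo-4-[(triethylsilyl)oxy]butan-2-one | CC[Si](CC)(CC)O[C@@H](c1ccc(OCc2ccccc2)c(OC)c1)[C@@H](C(=O)C=[N+]=[N-])CO[Si](c1ccccc1)(c1ccccc1)C(C)(C)C | intermediate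
16 | (3S,4R)-4-[4-(benzyloxy)-3-methoxyphenyl]-3-{[(tert-butyldiphenylsilyl)oxy]methyl}-1-diazo-4-hydroxybutan-2-one | O[C@@H](c1ccc(OCc2ccccc2)c(OC)c1)[C@@H](C(=O)C=[N+]=[N-])CO[Si](c1ccccc1)(c1ccccc1)C(C)(C)C | intermediate
17 | (4S,5R)-5-[4-(benzyloxy)-3-methoxyphenyl]-4-{[(tert-butyldiphenylsilyl)oxy]methyl}dihydrofuran-3(2H)-one | O=C1CO[C@@H](c2ccc(OCc3ccccc3)c(OC)c2)[C@@H]1CO[Si](c1ccccc1)(c1ccccc1)C(C)(C)C | intermediate
18 | [4-(benzyloxy)-3-methoxyphenyl]methanol | COc1cc(CO)ccc1OCc1ccccc1 | starting material
19 | {[4-(benzyloxy)-3-methoxyphenyl]methyl}triphenylphosphonium bromide | COc1cc(C[P+](c2ccccc2)(c2ccccc2)c2ccccc2)ccc1OCc1ccccc1.[Br-] | intermediate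
20 | {[4-(benzyloxy)-3-methoxyphenyl]methylidene}triphenylphosphorane | COc1cc(C=P(c2ccccc2)(c2ccccc2)c2ccccc2)ccc1OCc1ccccc1 | intermediate
21 | tert-butyl{[(2R,3S,4Z)-2-[4-(benzyloxy)-3-methoxyphenyl]-4-{[4-(benzyloxy)-3-methoxyphenyl]methylidene}tetrahydrofuran-3-yl]methoxy}diphenylsilane (Z drawn; E may accompany it) | COc1cc(/C=C2\CO[C@@H](c3ccc(OCc4ccccc4)c(OC)c3)[C@@H]2CO[Si](c2ccccc2)(c2ccccc2)C(C)(C)C)ccc1OCc1ccccc1 | intermediate
22 | [(2R,3S,4Z)-2-[4-(benzyloxy)-3-methoxyphenyl]-4-{[4-(benzyloxy)-3-methoxyphenyl]methylidene}tetrahydrofuran-3-yl]methanol | COc1cc(/C=C2\CO[C@@H](c3ccc(OCc4ccccc4)c(OC)c3)[C@@H]2CO)ccc1OCc1ccccc1 | intermediate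
23 | 4-(benzyloxy)benzoic acid | OC(=O)c1ccc(OCc2ccccc2)cc1 | starting material
24 | [(2R,3S,4Z)-2-[4-(benzyloxy)-3-methoxyphenyl]-4-{[4-(benzyloxy)-3-methoxyphenyl]methylidene}tetrahydrofuran-3-yl]methyl 4-(benzyloxy)benzoate | COc1cc(/C=C2\CO[C@@H](c3ccc(OCc4ccccc4)c(OC)c3)[C@@H]2COC(=O)c2ccc(OCc3ccccc3)cc2)ccc1OCc1ccccc1 | intermediate
25 | [(2R,3S,4S)-2-[4-(benzyloxy)-3-methoxyphenyl]-4-{[4-(benzyloxy)-3-methoxyphenyl]methyl}tetrahydrofuran-3-yl]methyl 4-(benzyloxy)benzoate | COc1cc(C[C@@H]2CO[C@@H](c3ccc(OCc4ccccc4)c(OC)c3)[C@@H]2COC(=O)c2ccc(OCc3ccccc3)cc2)ccc1OCc1ccccc1 | intermediate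
26 | agastinol, [(2R,3S,4S)-2-(4-hydroxy-3-methoxyphenyl)-4-[(4-hydroxy-3-methoxyphenyl)methyl]tetrahydrofuran-3-yl]methyl 4-hydroxybenzoate | COc1cc(C[C@@H]2CO[C@@H](c3ccc(O)c(OC)c3)[C@@H]2COC(=O)c2ccc(O)cc2)ccc1O | target

## Step count and least certain steps

Total: 14 steps. Longest linear sequence: 13 steps (steps 1–9 and 11–14, from 1); step 10 is a one-step side branch.

**Step 9 (key step).** The carbenoid may be diverted into attack on the electron-rich C2 aryl ring (aromatic substitution or cycloaddition through a six-membered approach) or into ylide formation at the silyl ether oxygen followed by a shift. It may also dimerise if the concentration is too high, because several donors sit at a similar distance from C5. Fallback: the same O1–C5 bond is closed ionically. Setting out from 16, one equivalent of HBr in Et2O at −30 °C should convert the diazoketone into the bromomethyl ketone F1. Ag2O in CH2Cl2 at rt then closes the ring by intramolecular Williamson alkylation (5-exo-tet) without a strong base that could trigger retro-aldol cleavage, and the sequence comes back to the route at 17.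

**Step 4.** The magnesium enolate may lose silanolate by β-elimination, addition to the electron-rich and therefore weakly electrophilic aldehyde may be slow, and anti selectivity may erode over the long reaction time at room temperature. Fallback: setting out from 6 and 7, 6 is enolised with Bu2BOTf and i-Pr2NEt in CH2Cl2 at −78 °C to the Z-configured dibutylboron enolate F2. This is added at −78 °C to 7 precomplexed with Et2AlCl. The open, Lewis-acid-mediated transition state on the auxiliary-chelated enolate should give the same anti adduct at a temperature where elimination is unlikely, and the sequence comes back to the route at 9.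

**Step 11.** The basic ylide may enolise 17 instead of adding to it, with loss of silanolate from the enolate toward C3, and addition to the α-branched ketone may be sluggish. Fallback: setting out from 18 and 17, SOCl2 converts 18 into the benzylic chloride F3, and Mg in THF gives the Grignard reagent F4. Addition of F4 to 17 in the presence of anhydrous CeCl3 at −78 °C (a weakly basic, strongly nucleophilic organocerium) should give the tertiary alcohol F5 with the hydroxyl cis to the silyloxymethyl group. Burgess reagent in toluene at 50 °C then dehydrates by syn elimination toward the benzylic methylene; elimination toward C3 is barred because the C3 hydrogen is anti to the leaving group. The sequence comes back to the route at 21.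

**Step 14.** Face selectivity at C4 may be insufficient with the ester as the only shielding group. Over-reduction is also possible, by hydrogenolysis of the allylic C5–O1 bond before saturation or of the benzylic C2–O1 bond once the para phenol is free. Fallback: the two events are separated and C4 is set earlier under a bulkier shield. Setting out from 21, hydrogenation of the alkene alone over Pd/C poisoned with Ph2S (or over Rh/Al2O3) in EtOAc, which should keep the benzyl ethers, gives the saturated silyl ether F6. Bu4NF gives the primary alcohol F7, and DIC/DMAP esterification with 23 gives 25, this time isolated, where the sequence comes back to the route. Only a brief O-debenzylation (Pd/C with 1,4-cyclohexadiene as hydrogen donor) then remains to reach 26.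

## Further compounds

F1 | step 9 | (3S,4R)-4-[4-(benzyloxy)-3-methoxyphenyl]-1-bromo-3-{[(tert-butyldiphenylsilyl)oxy]methyl}-4-hydroxybutan-2-one | O[C@@H](c1ccc(OCc2ccccc2)c(OC)c1)[C@@H](C(=O)CBr)CO[Si](c1ccccc1)(c1ccccc1)C(C)(C)C
F2 | step 4 | (R)-4-benzyl-3-[(Z)-3-[(tert-butyldiphenylsilyl)oxy]-1-[(dibutylboranyl)oxy]prop-1-en-1-yl]oxazolidin-2-one | CCCCB(CCCC)O/C(=C\CO[Si](c1ccccc1)(c1ccccc1)C(C)(C)C)N1[C@H](Cc2ccccc2)COC1=O
F3 | step 11 | 1-(benzyloxy)-4-(chloromethyl)-2-methoxybenzene | COc1cc(CCl)ccc1OCc1ccccc1
F4 | step 11 | {[4-(benzyloxy)-3-methoxyphenyl]methyl}magnesium chloride | COc1cc(C[Mg]Cl)ccc1OCc1ccccc1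
F5 | step 11 | (3S,4S,5R)-5-[4-(benzyloxy)-3-methoxyphenyl]-3-{[4-(benzyloxy)-3-methoxyphenyl]methyl}-4-{[(tert-butyldiphenylsilyl)oxy]methyl}tetrahydrofuran-3-ol | COc1cc(C[C@@]2(O)CO[C@@H](c3ccc(OCc4ccccc4)c(OC)c3)[C@@H]2CO[Si](c2ccccc2)(c2ccccc2)C(C)(C)C)ccc1OCc1ccccc1
F6 | step 14 | tert-butyl{[(2R,3S,4S)-2-[4-(benzyloxy)-3-methoxyphenyl]-4-{[4-(benzyloxy)-3-methoxyphenyl]methyl}tetrahydrofuran-3-yl]methoxy}diphenylsilane | COc1cc(C[C@@H]2CO[C@@H](c3ccc(OCc4ccccc4)c(OC)c3)[C@@H]2CO[Si](c2ccccc2)(c2ccccc2)C(C)(C)C)ccc1OCc1ccccc1
F7 | step 14 | [(2R,3S,4S)-2-[4-(benzyloxy)-3-methoxyphenyl]-4-{[4-(benzyloxy)-3-methoxyphenyl]methyl}tetrahydrofuran-3-yl]methanol | COc1cc(C[C@@H]2CO[C@@H](c3ccc(OCc4ccccc4)c(OC)c3)[C@@H]2CO)ccc1OCc1ccccc1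
A1 | alternative 1 | (R)-2-[4-(tert-butyldimethylsilyloxy)-3-methoxyphenyl]-2,5-dihydrofuran | COc1cc([C@@H]2OCC=C2)ccc1O[Si](C)(C)C(C)(C)C
A2 | alternative 1 | [4-(tert-butyldimethylsilyloxy)-3-methoxyphenyl]ketene | COc1cc(C=C=O)ccc1O[Si](C)(C)C(C)(C)C
A3 | alternative 1 | cis-fused 4,7-bis[4-(tert-butyldimethylsilyloxy)-3-methoxyphenyl]-3-oxabicyclo[3.2.0]heptan-6-one, both aryl groups exo | COc1cc([C@H]3[C@@H]2CO[C@@H](c4ccc(O[Si](C)(C)C(C)(C)C)c(OC)c4)[C@@H]2C3=O)ccc1O[Si](C)(C)C(C)(C)C
A4 | alternative 2 | (2S,5R)-2-[4-(tert-butyldimethylsilyloxy)-3-methoxyphenyl]-5-{[4-(tert-butyldimethylsilyloxy)-3-methoxyphenyl]methyl}-3-diazotetrahydro-4H-pyran-4-one | COc1cc(C[C@@H]2CO[C@@H](c3ccc(O[Si](C)(C)C(C)(C)C)c(OC)c3)C(=[N+]=[N-])C2=O)ccc1O[Si](C)(C)C(C)(C)C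
A5 | alternative 2 | methyl (2R,3R,4S)-2-[4-(tert-butyldimethylsilyloxy)-3-methoxyphenyl]-4-{[4-(tert-butyldimethylsilyloxy)-3-methoxyphenyl]methyl}tetrahydrofuran-3-carboxylate | COc1cc(C[C@@H]2CO[C@@H](c3ccc(O[Si](C)(C)C(C)(C)C)c(OC)c3)[C@@H]2C(=O)OC)ccc1O[Si](C)(C)C(C)(C)C
A6 | alternative 3 | (phenylselanyl)methyl ether of (1R,2S)-1,4-bis[4-(tert-butyldimethylsilyloxy)-3-methoxyphenyl]-2-[(tert-butyldimethylsilyloxy)methyl]but-3-yn-1-ol | c1ccccc1[Se]CO[C@@H](c1ccc(O[Si](C)(C)C(C)(C)C)c(OC)c1)[C@@H](C#Cc1ccc(O[Si](C)(C)C(C)(C)C)c(OC)c1)CO[Si](C)(C)C(C)(C)C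
A7 | alternative 3 | (2R,3S,4Z)-2-[4-(tert-butyldimethylsilyloxy)-3-methoxyphenyl]-4-{[4-(tert-butyldimethylsilyloxy)-3-methoxyphenyl]methylidene}-3-[(tert-butyldimethylsilyloxy)methyl]tetrahydrofuran | COc1cc(/C=C2\CO[C@@H](c3ccc(O[Si](C)(C)C(C)(C)C)c(OC)c3)[C@@H]2CO[Si](C)(C)C(C)(C)C)ccc1O[Si](C)(C)C(C)(C)C
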